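Readings and results are simulated for substances that don't exist, and the scatter is random.

The delta run, charged with 0.034 M of reagent in the second phase against 0.050 M of substrate, held 25.8% product at 3.00 min. The question is what that reading is worth for the flask charged with equal substrate and reagent.

all flasks: substrate 0.050 M

| charge | reagent in the second phase | remark | time | volume of the second phase over the first |
|---|---|---|---|---|
| beta | 0.050 M | the very flask that is asked about, followed so far |  |  |
| delta | 0.034 M | run made earlier |  |  |
| flask | 0.0500 M |  | 3.0 min | 1.0 |

beta run (percent of the substrate charged)

| time / s | product / % | substrate / % |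
|---|---|---|
| 10.0 | 3.5 | 96.4 |
| 15.0 | 6.3 | 92.3 |
| 25.0 | 9.1 | 87.3 |
| 40.0 | 12.5 | 83.1 |
| 50.0 | 15.6 | 80.0 |

delta run (percent of the substrate charged)

| time / min | product / % | substrate / % |
|---|---|---|
| 0.250 | 3.8 | 95.7 |
| 0.333 | 3.2 | 94.2 |
| 0.500 | 6.5 | 91.6 |
| 0.833 | 12.5 | 84.7 |
| 1.33 | 16.1 | 77.5 |
| 2.00 | 20.9 | 69.2 |
| 3.00 | 25.8 | 61.7 |

(standard deviation of a reading: 1 percentage point)

- in the second phase: reagent in the second phase; everything else is in the first
- charges count per volume of the first phase; a concentration in a rate is the amount of a species over the volume of its own phase; every rate counts per litre of the first phase
- steps under discussion: reagent in the reaction phase <-> reagent in the second phase; substrate + reagent in the reaction phase <-> product; substrate <-> dormant form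
- the earlier runs hold the two phases in the same ratio of volumes as the flask asked about

- grey: doubling the amount of reagent in the second phase, all else as stated
- red: doubling the transfer coefficient of the reagent in the second phase, all else as stated

1. amount of product at 3.0 min, in percent of the substrate charged
2. the change that raises the amount of product at 3.0 min, in percent of the substrate charged most ("none" if none brings more than 2 percentage points) (grey / red / none)
3. amount of product at 3.0 min, in percent of the substrate charged, after grey

My reckoning takes the rate of product as proportional to [substrate] and to the reagent not yet used, then inverts the integrated law on a single reading. The delta reading at 3.00 min gives 0.186 min⁻¹. Call this the pace: the apparent second-order rate constant times [substrate] as charged, read at a stated time.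

For equal charges the product fraction is pace × time over one plus pace × time. The first way therefore gives 35.8% at 3.0 min.

The second way uses the beta run itself. Its reading at 50.0 s gives a pace of 0.222 min⁻¹, which leads to 40.0%.

The two ways part, so one of them cheats. Delta at 0.833 min reads 0.261 min⁻¹, higher than its late pace. The pace read from delta thus sinks between those two readings, and the second way carries beta's early pace forward to 3.0 min. By 3.00 min, delta's product and substrate also read 12 percentage points short of the charge, and delta's late pace is read with that shortfall standing. I commit to 35.8%.

With the reagent doubled, the same law and pace give 59.9%. Beta at 10.0 s reads 0.218 min⁻¹, about its pace at 50.0 s. Beta shows no lag, though that reading of 3.5% is good to 1 point, so red should bring little and I choose grey.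

The forecast gives 37%, chooses grey and gives 61% after it, holding that “transfer is fast and not limiting”.

The flask gives 36.6%. Grey gives 59.4%, a gain of 23 points, against 0.15 points for red.

    reagent in the reaction phase ⇌ reagent in the second phase, rate k1*([reagent in the reaction phase] - [reagent in the second phase]/K1) per volume of the first phase (partition coefficient = 0.480, kL = 0.150 s⁻¹)
    substrate + reagent in the reaction phase ⇌ product (K = 77.0 L mol⁻¹, k = 0.130 L mol⁻¹ s⁻¹)
    substrate ⇌ dormant form (K = 1.00, k = 8.70 × 10⁻⁴ s⁻¹)

The same pace, carried to the flask left until 8.0 min, gives 59.8%. That flask holds 46.4% product, with 36.1% substrate and 17.5% dormant form, so the pace overshoots by 13 points. Its reaction phase holds 0.0181 M reagent, and [product]/([substrate][reagent in the reaction phase]) stands at 71.0 L mol⁻¹, against an equilibrium constant of 77 L mol⁻¹.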